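Numbering: eudesmane numbering is used throughout. Ring A is C1–C5 with C10, ring B is C5–C10, C14 is the methyl on C10, C15 the methyl on C4, and C11–C13 the isopropyl group on C7. Compounds 1–12 are those of the steps below.

## The problem

The target 12 is the 6-O-(E)-isoferulate of eudesmane-4β,6β-diol; the SMILES corresponds to 4S,5S,6R,7S,10R, that is 4β-OH/4α-CH3, 5α-H, 6β-O-acyl, 7β-isopropyl and 10β-CH3 on a trans-decalin. Five stereocentres must be set, four of them contiguous (C4–C7) around a ring-fusion carbon that lies between two fully substituted carbons, and the fifth (C10) is quaternary and cannot be corrected once made. The 4-hydroxyl, the 6-acyloxy group and C14 are all axial on the β face and mutually 1,3-syn, so the ester oxygen sits in the less stable axial position and C4 carries its larger group equatorial. A ring closure onto a trigonal C5 next to a tetrahedral C10 is expected to give the cis-fused decalin kinetically, so the trans fusion has to come from equilibration or from addition to the α face. The tertiary alcohol is β to C6 (dehydration, retro-aldol), the axial 6-hydroxyl is flanked by the isopropyl group and the ring fusion (slow acylation), and the cinnamate with its free phenol tolerates neither hydrogenation nor strong base, so it must come last. The feature that opens the problem is that C4(OH)(CH3) is β to C6 with the hydrogen-bearing C5 between them: at the C6-ketone oxidation level the ring A bond C4–C5 is an aldol bond, both of its stereocentres are reversible (C4 by retro-aldol, C5 by enolisation), and the configuration wanted is argued below to be the stable one. In addition, ring B with oxygen on C6, isopropyl on the neighbouring C7 and methyl on the meta carbon C10 has the substitution pattern of the p-menthan-3-ones, so ring B with all its substituents can be bought as one ten-carbon enone.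

## Retrosynthesis

Cut 1, the cinnamate Cα=Cβ bond of 12, not the ester C–O bond. Cutting the ester would need a phenol-protected isoferulic acid and the acylation of a very hindered axial alcohol with a bulky acyl donor. Cutting the olefin leads to aldehyde 11, which keeps its free phenol, and to malonic half-ester 10, which comes from diol 8 and the small acylating agent 9. The precursor 8 has lost the whole arylpropenoyl unit. The forward reaction must be E-selective and must spare the tertiary alcohol.

Cut 2, the C6–H bond of 8. The axial 6β-alcohol is the kinetic product of hydride addition to ketone 7 from the α face, because the β face is closed by C14 and the 4β-oxygen. This returns C6 to the ketone level that the aldol plan needs. The forward reaction must deliver hydride equatorially without enolising C5 or C7.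

Cut 3, the C7–H and C11–H bonds of 7. An α-isopropyl cyclohexanone is only weakly biased towards its equatorial epimer, so C7 is not left to equilibration. It is kept trigonal, as the isopropylidene enone 6, through the basic step and is set afterwards by hydrogen addition to the α face. The precursor 6 has one stereocentre fewer, at the cost of one hydrogenation.

Cut 4 (key), the C4–C5 bond of 6, a retro-aldol to diketone 5. The neighbouring aldol (C5–C6, with ring A as the ketone) is worse, because C6 would then be the carbinol formed under equilibrium, where the equatorial 6α-alcohol wins. A Robinson-type closure is worse, because it leaves a ketone on C3 and an olefin C4=C5 and erases both centres. In the chosen direction the carbinol is C4, whose geminal methyl group decides for the axial hydroxyl, and C5 is epimerisable. The precursor 5 is monocyclic with a single stereocentre. The forward step must close ring A regioselectively and set two centres under thermodynamic control.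

Cut 5, the C1–C10 bond. Unmasking the ketone (5 from ketal 4) and cutting next to the quaternary carbon leads to piperitenone 2, an achiral cross-conjugated dienone, and to Grignard reagent 3 from bromide 1. This is the only step that creates absolute configuration, and because 2 is achiral the catalyst acts alone, with no matched or mismatched pairing. The forward reaction must add at the ring β-carbon, not the isopropylidene carbon, and form the quaternary centre with high enantioselectivity.

## Roads not taken

Alternative 1: the most obvious plan cuts C1–C10 and C4=C5 as a Robinson annulation. (+)-Dihydrocarvone A1 and pent-1-en-3-one A2 would give (+)-α-cyperone A3, with C7 taken from the chiral pool. The chosen plan is better for four reasons. Base-mediated annulation of A1 with A2 favours the C10 epimer of A3, so a chiral-imine detour is needed. The oxygen of A3 ends on C3 and must be removed. C6 is still a methylene, and C4=C5 must be hydrated to 4β-OH/5α-H, which is not the direction that simple face-selective additions to this olefin give. A3 carries two of the five centres and the wrong oxidation pattern, and at least six redox steps follow, whereas the aldol of step 3 delivers the C4 and C6 oxygens in place.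

Alternative 2: cut C1–C10 and C4–C5 in a Diels–Alder sense. Thymoquinone A4, reacting through its methyl-bearing double bond, and (E)-1-(trimethylsilyloxy)buta-1,3-diene A5 would give the cis-fused adduct A6, with every ring carbon of the decalin present after one step. The chosen plan is better for three reasons. The nucleophilic terminus of A5 should bond to the unsubstituted carbon of that double bond, which places the oxygen on C1, so A6 would be the minor regioisomer. A4 has two similar double bonds and two nearly equivalent carbonyls, so up to four adducts are possible. In A6 the C9 carbonyl must still be removed, the C15 methyl added, and the fusion epimerised.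

Alternative 3: cut the C4–O bond last. Eudesman-6β-ol A7 would be converted to its N-(2,2,2-trifluoroethyl)carbamate A8. The forward key step on A8 is a nitrogen-radical 1,6-hydrogen transfer from the syn-axial C4–H, bromination, ring closure through the carbamate oxygen and hydrolysis to 8. The chosen plan is better for three reasons. A7 already holds the whole skeleton and four stereocentres plus a C4–H centre that must be set on purpose, so it is not simpler than 8. The nitrogen radical of A8 has a second tertiary C–H at the same distance (C11–H of the isopropyl group). At least three steps are added, whereas the aldol installs the C4 oxygen in the ring-forming step itself.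

Key step: step 3

Remark: piperitenone 2 is taken as a purchasable monoterpene ketone, and the enantiomer of the carbene ligand in step 1 is the one that gives the R-configured quaternary centre, to be fixed on a test scale.

## Steps

Step 1
Reactants: 1 2-(3-bromopropyl)-2-methyl-1,3-dioxolane; 2 piperitenone, 3-methyl-6-(propan-2-ylidene)cyclohex-2-en-1-one
Product: 4 (5R)-5-methyl-5-[3-(2-methyl-1,3-dioxolan-2-yl)propyl]-2-(propan-2-ylidene)cyclohexan-1-one, via Grignard reagent 3 (not isolated)
Conditions: Mg, Et2O, 35 °C (1 to 3); then 2, Cu(OTf)2 (3 mol %), chiral imidazolinium salt as N-heterocyclic carbene precursor (4 mol %), Et2O, −30 to 0 °C; H2O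
Reagents that add atoms: none
Why: Copper-catalysed asymmetric conjugate addition of a Grignard reagent to a β-methyl cyclohexenone with a chiral N-heterocyclic carbene ligand, the standard way to a methyl-bearing quaternary centre; the ring arm of 2 is trisubstituted and free at its α-carbon while the isopropylidene arm is tetrasubstituted and α-substituted, so the alkyl group should go to ring carbon 3 (C10), and since 2 is achiral the ligand alone sets this centre.

Step 2
Reactants: 4 (5R)-5-methyl-5-[3-(2-methyl-1,3-dioxolan-2-yl)propyl]-2-(propan-2-ylidene)cyclohexan-1-one
Product: 5 (5R)-5-methyl-5-(4-oxopentyl)-2-(propan-2-ylidene)cyclohexan-1-one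
Conditions: 1 M HCl, THF, 23 °C
Reagents that add atoms: water, O
Why: Acid-catalysed hydrolysis of a dioxolane; the enone and the quaternary centre are inert, and a short exposure at room temperature is chosen so that acid-promoted aldol condensation of the freed diketone does not set in.

Step 3
Reactants: 5 (5R)-5-methyl-5-(4-oxopentyl)-2-(propan-2-ylidene)cyclohexan-1-one
Product: 6 (4aR,8S,8aR)-8-hydroxy-4a,8-dimethyl-2-(propan-2-ylidene)octahydronaphthalen-1(2H)-one (4β-hydroxyeudesm-7(11)-en-6-one)
Conditions: KOt-Bu (0.2 equiv), THF–t-BuOH (4:1), 0 to 23 °C; AcOH
Reagents that add atoms: none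
Why: Catalytic tert-butoxide enolises the ring ketone at C5 (its only α-CH2, since C7 is trigonal) and the dienolate adds to the side-chain ketone C4 in a reversible intramolecular aldol addition, the ketone-donor counterpart of the ketol stage of a Robinson annulation. Ring A closes in the 6-(enolexo)-exo-trig mode by bonding C5 to C4. The other closures are disfavoured: the methyl-ketone enolate (C3) onto C6 would give a bridged bicyclo[3.3.1]nonanol at a hindered cross-conjugated carbonyl, and closures through C7 or C15 would be eight-membered. C4 is set under thermodynamic control through retro-aldol and re-addition: with hydroxyl axial (β) and methyl equatorial the carbinol meets the axial C14 only as an OH/CH3 pair, whereas its epimer would carry a CH3/CH3 syn-diaxial pair, estimated to cost 1.5 to 2 kcal/mol more. C5 is set under thermodynamic control through enolisation: the kinetic closure should be cis-fused, but in the trans-fused isomer the axial 4-hydroxyl is gauche to C6 and able to hydrogen-bond (or chelate potassium) to the C6 carbonyl, while the cis isomer of the same C4 configuration must either place C6 axial on ring A with the hydroxyl anti to it or carry the C15 methyl syn-diaxial to C9. C10, fixed in step 1 and not enolisable, is the reference for both new centres, and C7 is kept sp2 so that no weakly biased α-isopropyl ketone centre is exposed to base. The step therefore needs regioselectivity (C5 donor, C4 acceptor) and diastereoselectivity (4β-OH, trans fusion), both resting on the substitution pattern of 5; anhydrous catalytic alkoxide at or below room temperature is used to keep the tertiary ketol from dehydrating and the isopropylidene group from being lost as acetone.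

Step 4
Reactants: 6 (4aR,8S,8aR)-8-hydroxy-4a,8-dimethyl-2-(propan-2-ylidene)octahydronaphthalen-1(2H)-one
Product: 7 (2S,4aR,8S,8aR)-8-hydroxy-4a,8-dimethyl-2-(propan-2-yl)octahydronaphthalen-1(2H)-one (4β-hydroxyeudesman-6-one)
Conditions: H2 (1 atm), Pd/C (10 %), EtOAc, 23 °C
Reagents that add atoms: none
Why: Heterogeneous hydrogenation of a conjugated α-alkylidene ketone; the enone unit is close to planar and the β face of the bicycle is screened by the axial C14 methyl and the 4β-hydroxyl, so both hydrogens should arrive from the α face, which makes H-7 α and the isopropyl group β (equatorial), and the neutral medium leaves the new α-centre and the ketol untouched.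

Step 5
Reactants: 7 (2S,4aR,8S,8aR)-8-hydroxy-4a,8-dimethyl-2-(propan-2-yl)octahydronaphthalen-1(2H)-one
Product: 8 (1S,4aR,7S,8R,8aS)-1,4a-dimethyl-7-(propan-2-yl)decahydronaphthalene-1,8-diol (eudesmane-4β,6β-diol)
Conditions: LiBH(s-Bu)3 (2.5 equiv), THF, −78 to 0 °C; H2O
Reagents that add atoms: none
Why: A bulky trialkylborohydride attacks a cyclohexanone from the equatorial side, here the α face, because the axial (β) trajectory is closed by the syn-axial C14 methyl and the 4β-oxygen; as in the reduction of 2-isopropylcyclohexanones to the cis alcohols this gives the axial 6β-alcohol cis to the isopropyl group, at a temperature where C5 and C7 are not enolised.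

Step 6
Reactants: 8 (1S,4aR,7S,8R,8aS)-1,4a-dimethyl-7-(propan-2-yl)decahydronaphthalene-1,8-diol; 9 Meldrum's acid, 2,2-dimethyl-1,3-dioxane-4,6-dione
Product: 10 3-{[(1R,2S,4aR,8S,8aS)-8-hydroxy-4a,8-dimethyl-2-(propan-2-yl)decahydronaphthalen-1-yl]oxy}-3-oxopropanoic acid
Conditions: toluene, 100 °C
Reagents that add atoms: none
Why: Thermal ring-opening acylation of an alcohol by Meldrum's acid gives the malonic half-ester and acetone without activating agent or base; the secondary 6-hydroxyl, although axial, should react well ahead of the tertiary 4-hydroxyl, and no protecting group is needed.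

Step 7
Reactants: 10 3-{[(1R,2S,4aR,8S,8aS)-8-hydroxy-4a,8-dimethyl-2-(propan-2-yl)decahydronaphthalen-1-yl]oxy}-3-oxopropanoic acid; 11 isovanillin, 3-hydroxy-4-methoxybenzaldehyde
Product: 12 (1R,2S,4aR,8S,8aS)-8-hydroxy-4a,8-dimethyl-2-(propan-2-yl)decahydronaphthalen-1-yl (2E)-3-(3-hydroxy-4-methoxyphenyl)prop-2-enoate
Conditions: pyridine, piperidine (0.1 equiv), 70 °C
Reagents that add atoms: none
Why: Knoevenagel–Doebner condensation of a malonic half-ester with an aryl aldehyde: amine-catalysed condensation followed by decarboxylation gives the (E)-cinnamate directly, the free phenol of 11 is tolerated, and the mild base does not touch the hydroxy ester.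

## Compound list

1 | 2-(3-bromopropyl)-2-methyl-1,3-dioxolane | CC1(CCCBr)OCCO1 | starting material
2 | piperitenone, 3-methyl-6-(propan-2-ylidene)cyclohex-2-en-1-one | CC1=CC(=O)C(=C(C)C)CC1 | starting material
3 | [3-(2-methyl-1,3-dioxolan-2-yl)propyl]magnesium bromide | CC1(CCC[Mg]Br)OCCO1 | intermediate
4 | (5R)-5-methyl-5-[3-(2-methyl-1,3-dioxolan-2-yl)propyl]-2-(propan-2-ylidene)cyclohexan-1-one | O=C1C[C@](C)(CCCC2(C)OCCO2)CCC1=C(C)C | intermediate
5 | (5R)-5-methyl-5-(4-oxopentyl)-2-(propan-2-ylidene)cyclohexan-1-one | O=C1C[C@](C)(CCCC(C)=O)CCC1=C(C)C | intermediate
6 | (4aR,8S,8aR)-8-hydroxy-4a,8-dimethyl-2-(propan-2-ylidene)octahydronaphthalen-1(2H)-one | O=C2[C@@H]3[C@](C)(CCC[C@]3(C)O)CCC2=C(C)C | intermediate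
7 | (2S,4aR,8S,8aR)-8-hydroxy-4a,8-dimethyl-2-(propan-2-yl)octahydronaphthalen-1(2H)-one | O=C2[C@@H]3[C@](C)(CCC[C@]3(C)O)CC[C@H]2C(C)C | intermediate
8 | (1S,4aR,7S,8R,8aS)-1,4a-dimethyl-7-(propan-2-yl)decahydronaphthalene-1,8-diol | O[C@H]2[C@@H]3[C@](C)(CCC[C@]3(C)O)CC[C@H]2C(C)C | intermediate
9 | Meldrum's acid, 2,2-dimethyl-1,3-dioxane-4,6-dione | CC1(C)OC(=O)CC(=O)O1 | starting material
10 | 3-{[(1R,2S,4aR,8S,8aS)-8-hydroxy-4a,8-dimethyl-2-(propan-2-yl)decahydronaphthalen-1-yl]oxy}-3-oxopropanoic acid | OC(=O)CC(=O)O[C@H]2[C@@H]3[C@](C)(CCC[C@]3(C)O)CC[C@H]2C(C)C | intermediate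
11 | isovanillin, 3-hydroxy-4-methoxybenzaldehyde | COc1ccc(C=O)cc1O | starting material
12 | (1R,2S,4aR,8S,8aS)-8-hydroxy-4a,8-dimethyl-2-(propan-2-yl)decahydronaphthalen-1-yl (2E)-3-(3-hydroxy-4-methoxyphenyl)prop-2-enoate | COc1ccc(/C=C/C(=O)O[C@H]2[C@@H]3[C@](C)(CCC[C@]3(C)O)CC[C@H]2C(C)C)cc1O | target

## Step count and least certain steps

Total step count: 7. Longest linear sequence: 7 steps (from 1 and 2 to 12).

Step 3 (key step). The most likely failure is incomplete funnelling at the ring fusion: the estimated preference for the trans-fused ketol rests largely on the internal hydrogen bond and may shrink in the partly protic medium. Slow dehydration of the tertiary ketol to the cross-conjugated dienone, partial deconjugation of the isopropylidene group and an unfavourable position of the aldol equilibrium may accompany it. The fallback closes the ring reductively instead of by base catalysis. Setting out from 4, the kinetic enolate (LiN(SiMe3)2, THF, −78 °C; only the ring carbon next to the quaternary centre carries α-hydrogens) is brominated with NBS to (3R)-2-bromo-3-methyl-3-[3-(2-methyl-1,3-dioxolan-2-yl)propyl]-6-(propan-2-ylidene)cyclohexan-1-one F1, a mixture at the bromine-bearing carbon. Hydrolysis of F1 (1 M HCl, THF) gives (3R)-2-bromo-3-methyl-3-(4-oxopentyl)-6-(propan-2-ylidene)cyclohexan-1-one F2. Treatment of F2 with SmI2 (2.2 equiv, THF, −78 °C, then warming) generates the enolate regiospecifically and without a proton source. The intramolecular Reformatsky-type aldol addition gives a chelated aldolate, in which retro-aldol exchange can still correct C4 and C5 but no free base is present to dehydrate. Aqueous work-up returns to the route at 6.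

Step 1. The most likely failures are competing addition at the isopropylidene carbon, proton abstraction from the γ-methyl groups by the Grignard reagent, and lower enantioselectivity than with a simple enone because the cross-conjugated carbonyl binds the catalyst differently. The fallback moves the isopropylidene group to after the conjugate addition. Setting out from Grignard reagent 3, addition under the same catalysis to 3-methylcyclohex-2-en-1-one F3, the benchmark substrate of this reaction, gives (3S)-3-methyl-3-[3-(2-methyl-1,3-dioxolan-2-yl)propyl]cyclohexan-1-one F4, whose quaternary centre has the spatial arrangement of that in 4 although the descriptor differs. LiN(i-Pr)2 (THF, −78 °C) removes a proton from the methylene remote from the quaternary carbon of F4, and acetone gives (5R)-2-(2-hydroxypropan-2-yl)-5-methyl-5-[3-(2-methyl-1,3-dioxolan-2-yl)propyl]cyclohexan-1-one F5, a mixture at ring carbon 2. MsCl and Et3N convert F5 to 2-{(4R)-4-methyl-4-[3-(2-methyl-1,3-dioxolan-2-yl)propyl]-2-oxocyclohexyl}propan-2-yl methanesulfonate F6, and DBU eliminates methanesulfonate from F6 through the enolate to give 4, where the route is rejoined.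

Step 4. The most likely failure is poor facial selectivity: if the enone is twisted out of plane, hydrogen may be delivered from the equatorial (β) side, as in simple alkylidenecyclohexanes, and place the isopropyl group axial. The fallback changes the order of the two reductions and the mechanism of hydrogen delivery. Setting out from 6, Luche reduction (NaBH4, CeCl3·7H2O, MeOH, −40 °C) from the α face gives (1S,4aR,8S,8aS)-1,4a-dimethyl-7-(propan-2-ylidene)decahydronaphthalene-1,8-diol F7. Radical hydrogen-atom-transfer hydrogenation of F7 (Mn(dpm)3 cat., PhSiH3, t-BuOOH, i-PrOH) then passes through a tertiary ring radical at C7 next to a carbinol carbon, not a carbonyl carbon. There the equatorial isopropyl isomer is strongly preferred and is the one formed by axial hydrogen delivery. This returns to the route at 8 and bypasses 7.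

Step 6. The most likely failure is slow or unselective acylation: the 6-hydroxyl is axial, flanked by the isopropyl group and syn to C14 and the 4-hydroxyl, so the tertiary alcohol may compete or be dehydrated by the acidic half-ester at 100 °C. The fallback acylates at room temperature with a small activated acid and forms the olefin by phosphonate chemistry. Setting out from 8, diethylphosphonoacetic acid with DCC and DMAP (CH2Cl2, 23 °C) gives (1R,2S,4aR,8S,8aS)-8-hydroxy-4a,8-dimethyl-2-(propan-2-yl)decahydronaphthalen-1-yl 2-(diethoxyphosphoryl)acetate F8. Horner–Wadsworth–Emmons olefination of F8 with 11 (LiCl, DBU in excess to cover the phenol, MeCN) comes back to the route at 12 and bypasses 10.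

## Further compounds

F1 | step 3 | (3R)-2-bromo-3-methyl-3-[3-(2-methyl-1,3-dioxolan-2-yl)propyl]-6-(propan-2-ylidene)cyclohexan-1-one | O=C1C(Br)[C@](C)(CCCC2(C)OCCO2)CCC1=C(C)C
F2 | step 3 | (3R)-2-bromo-3-methyl-3-(4-oxopentyl)-6-(propan-2-ylidene)cyclohexan-1-one | O=C1C(Br)[C@](C)(CCCC(C)=O)CCC1=C(C)C
F3 | step 1 | 3-methylcyclohex-2-en-1-one | CC1=CC(=O)CCC1
F4 | step 1 | (3S)-3-methyl-3-[3-(2-methyl-1,3-dioxolan-2-yl)propyl]cyclohexan-1-one | O=C1C[C@](C)(CCCC2(C)OCCO2)CCC1
F5 | step 1 | (5R)-2-(2-hydroxypropan-2-yl)-5-methyl-5-[3-(2-methyl-1,3-dioxolan-2-yl)propyl]cyclohexan-1-one | O=C1C[C@](C)(CCCC2(C)OCCO2)CCC1C(C)(C)O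
F6 | step 1 | 2-{(4R)-4-methyl-4-[3-(2-methyl-1,3-dioxolan-2-yl)propyl]-2-oxocyclohexyl}propan-2-yl methanesulfonate | O=C1C[C@](C)(CCCC2(C)OCCO2)CCC1C(C)(C)OS(C)(=O)=O
F7 | step 4 | (1S,4aR,8S,8aS)-1,4a-dimethyl-7-(propan-2-ylidene)decahydronaphthalene-1,8-diol | O[C@H]2[C@@H]3[C@](C)(CCC[C@]3(C)O)CCC2=C(C)C
F8 | step 6 | (1R,2S,4aR,8S,8aS)-8-hydroxy-4a,8-dimethyl-2-(propan-2-yl)decahydronaphthalen-1-yl 2-(diethoxyphosphoryl)acetate | CCOP(=O)(OCC)CC(=O)O[C@H]2[C@@H]3[C@](C)(CCC[C@]3(C)O)CC[C@H]2C(C)C
A1 | alternative 1 | (+)-dihydrocarvone, (2R,5R)-2-methyl-5-(prop-1-en-2-yl)cyclohexan-1-one | CC(=C)[C@@H]1CC[C@@H](C)C(=O)C1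
A2 | alternative 1 | pent-1-en-3-one | CCC(=O)C=C
A3 | alternative 1 | (+)-α-cyperone, (4aS,7R)-1,4a-dimethyl-7-(prop-1-en-2-yl)-4,4a,5,6,7,8-hexahydronaphthalen-2(3H)-one | O=C1CC[C@]2(C)CC[C@@H](C(C)=C)CC2=C1C
A4 | alternative 2 | thymoquinone, 2-methyl-5-(propan-2-yl)cyclohexa-2,5-diene-1,4-dione | CC1=CC(=O)C(C(C)C)=CC1=O
A5 | alternative 2 | (E)-1-(trimethylsilyloxy)buta-1,3-diene | C=C/C=C/O[Si](C)(C)C
A6 | alternative 2 | cis-fused adduct (racemic, one enantiomer drawn), 4a-methyl-2-(propan-2-yl)-8-(trimethylsilyloxy)-4a,5,8,8a-tetrahydronaphthalene-1,4-dione | CC(C)C1=CC(=O)[C@@]2(C)CC=C[C@@H](O[Si](C)(C)C)[C@H]2C1=O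
A7 | alternative 3 | eudesman-6β-ol, (1R,2S,4aR,8R,8aS)-4a,8-dimethyl-2-(propan-2-yl)decahydronaphthalen-1-ol | O[C@H]2[C@@H]3[C@](C)(CCC[C@H]3C)CC[C@H]2C(C)C
A8 | alternative 3 | (1R,2S,4aR,8R,8aS)-4a,8-dimethyl-2-(propan-2-yl)decahydronaphthalen-1-yl N-(2,2,2-trifluoroethyl)carbamate | FC(F)(F)CNC(=O)O[C@H]2[C@@H]3[C@](C)(CCC[C@H]3C)CC[C@H]2C(C)C
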